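**Retrosynthetic overview**

1. Ring numbering used throughout: C-1 bears the side chain, C-2 is C(CH3)OH, C-3 and C-4 are CH2, C-5 is CHOH, C-6 is C(CH3)2. The aryl ether is cut last (Mitsunobu of umbelliferone with a tetraol), because the coumarin tolerates neither hydrazine nor organometallic reagents.
2. The cis C-2/C-5 diol comes from a Wharton transposition of a 4,5-epoxy-3-ketone: the oxirane oxygen becomes the C-5 hydroxyl and the C-3 carbonyl is erased. Before that, C-2 is methylated and then hydroxylated anti to the side chain.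
3. The side chain is joined at C-1 by copper-catalysed asymmetric 1,4-addition of a dialkylzinc, made from (R)-linalool, to the cross-conjugated epoxy enone.
4. The cyclohexane is the only ring formed and it is formed first, closed at C-4–C-5 by aldol condensation inside a one-pot amine-catalysed annulation–epoxidation of isobutyraldehyde and methyl vinyl ketone.
5. Enabling feature: C-6(CH3)2–C-5H(OH)–C-4H2 is an isobutyraldehyde unit. As a formyl carbon, C-5 has no α-hydrogen (C-6 is quaternary), so the 1,5-keto aldehyde has a single aldol mode, and the C-5 oxygen is returned as the oxirane of the resulting enone.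

Key step: step 1

Remark: (R)-(−)-linalool of high enantiomeric purity is taken as commercial. The absolute sense of the two catalyst-controlled steps (1 and 7) is fixed by the choice of catalyst antipode (quinine- or quinidine-derived amine; (S,R,R)- or (R,S,S)-phosphoramidite), and the one giving the drawn configuration is used. Bicyclic intermediates are numbered as 7-oxabicyclo[4.1.0]heptanes: C-1 and C-6 are the oxirane carbons, C-2 the carbonyl, C-5 the quaternary carbon.

**Step 1**
Reactants: 1 isobutyraldehyde; 2 methyl vinyl ketone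
Product: 5 (1S,6S)-5,5-dimethyl-7-oxabicyclo[4.1.0]heptan-2-one, via Michael adduct 3 (not isolated), via enone 4 (not isolated)
Conditions: 9-amino-9-deoxy-epi-quinine (10 mol %), CF3CO2H (20 mol %), dioxane, 40 °C; then 50 % aq. H2O2 (1.5 equiv), 30–50 °C
Reagents that add atoms: hydrogen peroxide, OO
Why: The primary-amine salt converts isobutyraldehyde into its enamine, which adds to the iminium-activated vinyl ketone to give keto aldehyde 3; the methyl-ketone enamine then attacks the formyl carbon and water is lost to give enone 4, whose iminium ion takes up H2O2 at the β-carbon before the resulting enamine closes the oxirane on the O–O bond. The closest known reactions are the Robinson-type annulation of isobutyraldehyde with methyl vinyl ketone under acid or amine catalysis and the primary-amine-salt-catalysed asymmetric epoxidation of cyclohexenones with aqueous H2O2, here run in one flask with one catalyst. The carbocycle is closed by a 6-(enolendo)-exo-trig aldol addition followed by dehydration (this is the C-4–C-5 bond of the target ring), and the oxirane by 3-exo-tet displacement at oxygen. The two new stereocentres are the oxirane carbons (cis fusion is compulsory), and their absolute configuration is set by the cinchona amine, which shields one face of the ring iminium ion. The step needs site selectivity in the aldol and enantioface selectivity in the epoxidation: the formyl carbon has no α-hydrogen and the internal ketone enamine could only close a four-membered ring, so there is a single aldol mode, and the quaternary carbon rules out dienamine formation. H2O2 is added only after 4 has formed so that the aldehyde is not oxidised.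

**Step 2**
Reactants: 5 (1S,6S)-5,5-dimethyl-7-oxabicyclo[4.1.0]heptan-2-one
Product: 8 (1S,6S)-5,5-dimethyl-7-oxabicyclo[4.1.0]hept-3-en-2-one, via lithium enolate 6 (not isolated), via silyl enol ether 7 (not isolated)
Conditions: LiN(iPr)2 (LDA), THF, −78 °C; Me3SiCl; then Pd(OAc)2 (1.05 equiv), MeCN, rt
Reagents that add atoms: none
Why: Saegusa–Ito dehydrogenation: C-3 is the only enolisable position (C-1 is an oxirane carbon, C-5 is quaternary), so kinetic enolisation, O-silylation and palladium-mediated dehydrosilylation should give the cross-conjugated epoxy enone with both oxirane stereocentres untouched.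

**Step 3**
Reactants: 9 (R)-(−)-linalool
Product: 11 (3R)-3,7-dimethyloct-6-ene-1,3-diol, via alkylborane 10 (not isolated)
Conditions: 9-BBN (2.2 equiv), THF, 0 °C → rt; then NaOH, 30 % H2O2, 0 °C
Reagents that add atoms: hydrogen peroxide, OO
Why: Brown hydroboration–oxidation with 9-BBN is selective for the monosubstituted vinyl group over the trisubstituted alkene and anti-Markovnikov, so the primary alcohol should form while the tertiary carbinol stereocentre is untouched.

**Step 4**
Reactants: 11 (3R)-3,7-dimethyloct-6-ene-1,3-diol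
Product: 12 (4R)-2,2,4-trimethyl-4-(4-methylpent-3-en-1-yl)-1,3-dioxane
Conditions: Me2C(OMe)2, PPTS (cat.), CH2Cl2, rt
Reagents that add atoms: 2,2-dimethoxypropane, COC(C)(C)OC
Why: Acid-catalysed transacetalisation ties the primary and tertiary hydroxyls of the 1,3-diol into a six-membered acetonide, which protects both oxygens until step 12.

**Step 5**
Reactants: 12 (4R)-2,2,4-trimethyl-4-(4-methylpent-3-en-1-yl)-1,3-dioxane
Product: 13 3-[(4R)-2,2,4-trimethyl-1,3-dioxan-4-yl]propanoic acid
Conditions: RuCl3 (2 mol %), NaIO4 (4 equiv), NaHCO3, EtOAc/MeCN/H2O, rt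
Reagents that add atoms: sodium periodate, [Na+].[O-]I(=O)(=O)=O; water, O
Why: RuO4-catalysed oxidative cleavage of the trisubstituted alkene should give the carboxylic acid and acetone, the buffered medium sparing the acetonide.

**Step 6**
Reactants: 13 3-[(4R)-2,2,4-trimethyl-1,3-dioxan-4-yl]propanoic acid
Product: 14 (4S)-4-(2-iodoethyl)-2,2,4-trimethyl-1,3-dioxane
Conditions: PhI(OAc)2, I2, cyclohexane, hν (tungsten lamp), reflux
Reagents that add atoms: iodine, II
Why: Photolytic iododecarboxylation (Hunsdiecker-type): the acyl hypoiodite fragments to CO2 and a primary alkyl radical that is trapped by iodine; the stereocentre is not involved (the descriptor changes to S only through CIP priorities).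

**Step 7**
Reactants: 8 (1S,6S)-5,5-dimethyl-7-oxabicyclo[4.1.0]hept-3-en-2-one; 14 (4S)-4-(2-iodoethyl)-2,2,4-trimethyl-1,3-dioxane
Product: 17 (1S,4R,6S)-5,5-dimethyl-4-{2-[(4R)-2,2,4-trimethyl-1,3-dioxan-4-yl]ethyl}-7-oxabicyclo[4.1.0]heptan-2-one, via dialkylzinc 15 (not isolated), via zinc enolate 16 (not isolated)
Conditions: 14, Et2Zn (neat, excess), CuI (0.3 mol %), 50 °C, then volatiles removed in vacuo; 8, Cu(OTf)2 (2 mol %), (S,R,R)-O,O'-(1,1'-binaphthyl-2,2'-diyl) N,N-bis(1-phenylethyl)phosphoramidite (4 mol %), toluene, −30 °C; aq. NH4Cl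
Reagents that add atoms: none
Why: Iodine–zinc exchange gives the salt-free dialkylzinc, and copper–phosphoramidite-catalysed asymmetric conjugate addition, well precedented for 4,4-dimethylcyclohex-2-enone, should transfer the alkyl group to C-4 next to the quaternary carbon; the new stereocentre (4R, side chain trans to the oxirane oxygen) is set by the ligand.

**Step 8**
Reactants: 17 (1S,4R,6S)-5,5-dimethyl-4-{2-[(4R)-2,2,4-trimethyl-1,3-dioxan-4-yl]ethyl}-7-oxabicyclo[4.1.0]heptan-2-one
Product: 19 (1S,3R,4R,6S)-3,5,5-trimethyl-4-{2-[(4R)-2,2,4-trimethyl-1,3-dioxan-4-yl]ethyl}-7-oxabicyclo[4.1.0]heptan-2-one, via lithium enolate 18 (not isolated)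
Conditions: LiN(iPr)2 (LDA), THF, −78 °C; MeI, −78 → −20 °C
Reagents that add atoms: iodomethane, CI
Why: Kinetic enolisation is possible only at C-3, and enolate alkylation should place the methyl trans to the neighbouring side chain; this centre is enolised again in step 9, so its configuration is of no consequence.

**Step 9**
Reactants: 19 (1S,3R,4R,6S)-3,5,5-trimethyl-4-{2-[(4R)-2,2,4-trimethyl-1,3-dioxan-4-yl]ethyl}-7-oxabicyclo[4.1.0]heptan-2-one
Product: 21 (1S,3R,4S,6S)-3-hydroxy-3,5,5-trimethyl-4-{2-[(4R)-2,2,4-trimethyl-1,3-dioxan-4-yl]ethyl}-7-oxabicyclo[4.1.0]heptan-2-one, via potassium enolate 20 (not isolated)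
Conditions: KN(SiMe3)2 (KHMDS), THF, −78 °C; 2-(phenylsulfonyl)-3-phenyloxaziridine; aq. NH4Cl
Reagents that add atoms: 2-(phenylsulfonyl)-3-phenyloxaziridine, O=S(=O)(N1OC1c1ccccc1)c1ccccc1
Why: Davis oxidation of the tetrasubstituted enolate: the C-4 side chain sits pseudo-axial to avoid allylic 1,2-strain with the enolate methyl, so oxygen should be delivered to C-3 from the opposite face, giving the hydroxyl trans to the side chain and cis to the oxirane (3R).

**Step 10**
Reactants: 21 (1S,3R,4S,6S)-3-hydroxy-3,5,5-trimethyl-4-{2-[(4R)-2,2,4-trimethyl-1,3-dioxan-4-yl]ethyl}-7-oxabicyclo[4.1.0]heptan-2-one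
Product: 23 (1S,4R,6S)-1,5,5-trimethyl-6-{2-[(4R)-2,2,4-trimethyl-1,3-dioxan-4-yl]ethyl}cyclohex-2-ene-1,4-diol, via hydrazone 22 (not isolated)
Conditions: N2H4·H2O (3 equiv), AcOH (cat.), MeOH, 0 °C → rt
Reagents that add atoms: none
Why: Wharton transposition: the hydrazone of the α,β-epoxy ketone opens the oxirane to an alkenyl diazene that loses N2, which removes the carbonyl oxygen and leaves the former oxirane C–O bond as the secondary carbinol with retention, hence cis to the tertiary hydroxyl.

**Step 11**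
Reactants: 23 (1S,4R,6S)-1,5,5-trimethyl-6-{2-[(4R)-2,2,4-trimethyl-1,3-dioxan-4-yl]ethyl}cyclohex-2-ene-1,4-diol
Product: 24 (1S,2S,4R)-1,3,3-trimethyl-2-{2-[(4R)-2,2,4-trimethyl-1,3-dioxan-4-yl]ethyl}cyclohexane-1,4-diol
Conditions: H2 (1 atm), PtO2, EtOAc, rt
Reagents that add atoms: none
Why: Heterogeneous hydrogenation of the cis-disubstituted ring alkene over Adams' catalyst in a neutral solvent forms no stereocentre and should keep allylic C–O hydrogenolysis low.

**Step 12**
Reactants: 24 (1S,2S,4R)-1,3,3-trimethyl-2-{2-[(4R)-2,2,4-trimethyl-1,3-dioxan-4-yl]ethyl}cyclohexane-1,4-diol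
Product: 25 (1S,2S,4R)-2-[(3R)-3,5-dihydroxy-3-methylpentyl]-1,3,3-trimethylcyclohexane-1,4-diol
Conditions: AcOH/THF/H2O (3:1:1), 40 °C
Reagents that add atoms: none
Why: Acid-catalysed acetonide hydrolysis releases the primary and the side-chain tertiary hydroxyl; the saturated ring carbinols should be stable to dilute acetic acid.

**Step 13**
Reactants: 25 (1S,2S,4R)-2-[(3R)-3,5-dihydroxy-3-methylpentyl]-1,3,3-trimethylcyclohexane-1,4-diol; 26 umbelliferone (7-hydroxy-2H-chromen-2-one)
Product: 27 7-{[(3R)-5-[(1S,2S,5R)-2,5-dihydroxy-2,6,6-trimethylcyclohexyl]-3-hydroxy-3-methylpentyl]oxy}-2H-chromen-2-one (CNP0210598.1)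
Conditions: PPh3, DIAD, THF, 0 °C → rt
Reagents that add atoms: none
Why: Mitsunobu etherification: only the unhindered primary alcohol should form a reactive alkoxyphosphonium ion, which the acidic 7-hydroxyl of umbelliferone displaces; the neopentyl secondary and the two tertiary hydroxyls should not react.

**Compound list**

1 | isobutyraldehyde (2-methylpropanal) | CC(C)C=O | starting material
2 | methyl vinyl ketone (but-3-en-2-one) | CC(=O)C=C | starting material
3 | 2,2-dimethyl-5-oxohexanal | CC(=O)CCC(C)(C)C=O | intermediate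
4 | 4,4-dimethylcyclohex-2-en-1-one | CC1(C)CCC(=O)C=C1 | intermediate
5 | (1S,6S)-5,5-dimethyl-7-oxabicyclo[4.1.0]heptan-2-one | CC1(C)[C@@H]2O[C@@H]2C(=O)CC1 | intermediate
6 | lithium (1S,6S)-5,5-dimethyl-7-oxabicyclo[4.1.0]hept-2-en-2-olate | CC1(C)[C@@H]2O[C@@H]2C(O[Li])=CC1 | intermediate
7 | trimethyl{[(1S,6S)-5,5-dimethyl-7-oxabicyclo[4.1.0]hept-2-en-2-yl]oxy}silane | CC1(C)[C@@H]2O[C@@H]2C(O[Si](C)(C)C)=CC1 | intermediate
8 | (1S,6S)-5,5-dimethyl-7-oxabicyclo[4.1.0]hept-3-en-2-one | CC1(C)[C@@H]2O[C@@H]2C(=O)C=C1 | intermediate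
9 | (R)-(−)-linalool, (3R)-3,7-dimethylocta-1,6-dien-3-ol | C=C[C@](C)(O)CCC=C(C)C | starting material
10 | (3S)-1-(9-borabicyclo[3.3.1]nonan-9-yl)-3,7-dimethyloct-6-en-3-ol (same spatial arrangement as 9) | C[C@](O)(CCB1C2CCCC1CCC2)CCC=C(C)C | intermediate
11 | (3R)-3,7-dimethyloct-6-ene-1,3-diol | OCC[C@](C)(O)CCC=C(C)C | intermediate
12 | (4R)-2,2,4-trimethyl-4-(4-methylpent-3-en-1-yl)-1,3-dioxane | CC1(C)OCC[C@@](C)(CCC=C(C)C)O1 | intermediate
13 | 3-[(4R)-2,2,4-trimethyl-1,3-dioxan-4-yl]propanoic acid | CC1(C)OCC[C@@](C)(CCC(=O)O)O1 | intermediate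
14 | (4S)-4-(2-iodoethyl)-2,2,4-trimethyl-1,3-dioxane | CC1(C)OCC[C@@](C)(CCI)O1 | intermediate
15 | bis{2-[(4S)-2,2,4-trimethyl-1,3-dioxan-4-yl]ethyl}zinc | [Zn](CC[C@]1(C)CCOC(C)(C)O1)CC[C@]2(C)CCOC(C)(C)O2 | intermediate
16 | alkylzinc enolate of 17 (O–Zn–alkyl, enolate C-2=C-3; C-1 S, C-4 R, C-6 S) | CC1(C)[C@@H]2O[C@@H]2C(O[Zn]CC[C@]3(C)CCOC(C)(C)O3)=C[C@H]1CC[C@]4(C)CCOC(C)(C)O4 | intermediate
17 | (1S,4R,6S)-5,5-dimethyl-4-{2-[(4R)-2,2,4-trimethyl-1,3-dioxan-4-yl]ethyl}-7-oxabicyclo[4.1.0]heptan-2-one | CC1(C)[C@@H]2O[C@@H]2C(=O)C[C@H]1CC[C@]3(C)CCOC(C)(C)O3 | intermediate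
18 | lithium enolate of 17 (enolate C-2=C-3; other centres unchanged) | CC1(C)[C@@H]2O[C@@H]2C(O[Li])=C[C@H]1CC[C@]3(C)CCOC(C)(C)O3 | intermediate
19 | (1S,3R,4R,6S)-3,5,5-trimethyl-4-{2-[(4R)-2,2,4-trimethyl-1,3-dioxan-4-yl]ethyl}-7-oxabicyclo[4.1.0]heptan-2-one | CC1(C)[C@@H]2O[C@@H]2C(=O)[C@H](C)[C@H]1CC[C@]3(C)CCOC(C)(C)O3 | intermediate
20 | potassium enolate of 19 (enolate C-2=C-3; other centres unchanged) | CC1(C)[C@@H]2O[C@@H]2C(O[K])=C(C)[C@H]1CC[C@]3(C)CCOC(C)(C)O3 | intermediate
21 | (1S,3R,4S,6S)-3-hydroxy-3,5,5-trimethyl-4-{2-[(4R)-2,2,4-trimethyl-1,3-dioxan-4-yl]ethyl}-7-oxabicyclo[4.1.0]heptan-2-one | CC1(C)[C@@H]2O[C@@H]2C(=O)[C@](C)(O)[C@H]1CC[C@]3(C)CCOC(C)(C)O3 | intermediate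
22 | hydrazone of 21 (C-2=N–NH2; all centres unchanged) | CC1(C)[C@@H]2O[C@@H]2C(=NN)[C@](C)(O)[C@H]1CC[C@]3(C)CCOC(C)(C)O3 | intermediate
23 | (1S,4R,6S)-1,5,5-trimethyl-6-{2-[(4R)-2,2,4-trimethyl-1,3-dioxan-4-yl]ethyl}cyclohex-2-ene-1,4-diol | CC1(C)[C@H](O)C=C[C@](C)(O)[C@H]1CC[C@]2(C)CCOC(C)(C)O2 | intermediate
24 | (1S,2S,4R)-1,3,3-trimethyl-2-{2-[(4R)-2,2,4-trimethyl-1,3-dioxan-4-yl]ethyl}cyclohexane-1,4-diol | CC1(C)[C@H](O)CC[C@](C)(O)[C@H]1CC[C@]2(C)CCOC(C)(C)O2 | intermediate
25 | (1S,2S,4R)-2-[(3R)-3,5-dihydroxy-3-methylpentyl]-1,3,3-trimethylcyclohexane-1,4-diol | CC1(C)[C@H](O)CC[C@](C)(O)[C@H]1CC[C@@](C)(O)CCO | intermediate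
26 | umbelliferone (7-hydroxy-2H-chromen-2-one) | Oc1ccc2ccc(=O)oc2c1 | starting material
27 | 7-{[(3R)-5-[(1S,2S,5R)-2,5-dihydroxy-2,6,6-trimethylcyclohexyl]-3-hydroxy-3-methylpentyl]oxy}-2H-chromen-2-one | CC1(C)[C@H](O)CC[C@](C)(O)[C@H]1CC[C@@](C)(O)CCOc1ccc2ccc(=O)oc2c1 | target

**Totals**

Total step count: 13. Longest linear sequence: 11 steps (steps 3–6, then 7–13); the ring branch (steps 1–2, then 7–13) has 9.

**Steps most likely to fail**

Step 1. The two stages may not tolerate each other in one flask (oxidation of residual aldehyde and of the amine by H2O2), or enantioface selection at the neopentyl β-carbon may be poor. Fallback: the fallback sets out from 4, isolated by distillation after the annulation stage, and comes back at 5. Corey–Bakshi–Shibata reduction ((S)-Me-CBS oxazaborolidine, BH3·SMe2) should give (R)-4,4-dimethylcyclohex-2-en-1-ol F1. Hydroxyl-directed epoxidation (VO(acac)2, tBuOOH) should then place the oxirane syn to the hydroxyl to give (1R,2R,6S)-5,5-dimethyl-7-oxabicyclo[4.1.0]heptan-2-ol F2. Dess–Martin oxidation returns to 5. Here the oxirane configuration is relayed from a carbinol centre instead of being set by an iminium catalyst.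

Step 7. The copper–zinc reagent may open the oxirane reductively (loss of the C-5 oxygen), or transfer of the γ-alkoxyalkyl group to the hindered β-carbon may be slow. Fallback: the fallback sets out from 8 and 14 and comes back at 17. A radical Giese addition is used instead of the organometallic one: iodide 14, (Me3Si)3SiH and Et3B/air in toluene at 0 °C generate the primary alkyl radical, which adds to C-4 of enone 8, and the α-keto radical is reduced by the silane to give 17 directly. No reducing metal is present, so the oxirane should survive. Facial selectivity then rests on the substrate (approach anti to the oxirane oxygen), and C-4 epimers would be separated at 17. This fallback makes no new compound (F0).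

Step 10. Hydrazone formation at a ketone flanked by a quaternary carbinol and an oxirane may be slow, so that the alkenyl diazene decomposes by other paths. Fallback: the fallback sets out from 21 and comes back at 23. NaBH4 (MeOH, 0 °C) should give (1R,2S,3R,4S,6S)-3,5,5-trimethyl-4-{2-[(4R)-2,2,4-trimethyl-1,3-dioxan-4-yl]ethyl}-7-oxabicyclo[4.1.0]heptane-2,3-diol F3 (drawn as the C-2 epimer with hydroxyl cis to the oxirane; either epimer serves). PhOC(S)Cl, pyridine and DMAP should acylate only the secondary hydroxyl to give O-[(1S,2S,3R,4S,6S)-3-hydroxy-3,5,5-trimethyl-4-{2-[(4R)-2,2,4-trimethyl-1,3-dioxan-4-yl]ethyl}-7-oxabicyclo[4.1.0]heptan-2-yl] O-phenyl carbonothioate F4. Bu3SnH (high concentration) and AIBN in toluene at 80 °C then generate the C-2 radical, which opens the oxirane; the alkoxyl radical is reduced by the stannane (radical deoxygenative transposition of the Barton–McCombie type) to give 23.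

**Further compounds**

F1 | step 1 | (R)-4,4-dimethylcyclohex-2-en-1-ol | CC1(C)C=C[C@H](O)CC1
F2 | step 1 | (1R,2R,6S)-5,5-dimethyl-7-oxabicyclo[4.1.0]heptan-2-ol | CC1(C)[C@@H]2O[C@@H]2[C@H](O)CC1
F0 | step 7 | none | none
F3 | step 10 | (1R,2S,3R,4S,6S)-3,5,5-trimethyl-4-{2-[(4R)-2,2,4-trimethyl-1,3-dioxan-4-yl]ethyl}-7-oxabicyclo[4.1.0]heptane-2,3-diol | CC1(C)[C@@H]2O[C@@H]2[C@H](O)[C@](C)(O)[C@H]1CC[C@]3(C)CCOC(C)(C)O3
F4 | step 10 | O-[(1S,2S,3R,4S,6S)-3-hydroxy-3,5,5-trimethyl-4-{2-[(4R)-2,2,4-trimethyl-1,3-dioxan-4-yl]ethyl}-7-oxabicyclo[4.1.0]heptan-2-yl] O-phenyl carbonothioate | CC1(C)[C@@H]2O[C@@H]2[C@H](OC(=S)Oc3ccccc3)[C@](C)(O)[C@H]1CC[C@]4(C)CCOC(C)(C)O4
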